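**Plan**

Retrosynthesis: the ester C–O bond at O3 is cut first (diol plus (S)-3-methylpentanoic acid), then the C3–O bond (allylic hydroxylation of a Δ1 alkene), then in one operation the ring A bond C2–C3 together with the C4–OH bond, which opens ring A to a monocyclic 1,5-enyne; further back, C7=C11 (acetone aldol), the alkyne carbon C2, the C10–C1 bond (conjugate addition) and, in the reverse sense, the C7–C4 cyclobutane bond of verbenone.
Forward: ring B is the six-membered ring of (1R,5R)-verbenone, whose ten carbons become C5–C10, C14 and, from the gem-dimethyl bridge, C4, C3 and C15; vinyl addition, vinyl-to-ethynyl change and cyclobutane opening give the enyne, C7 receives the isopropylidene group, and ring A is closed last, then oxidised at C3, saturated and acylated.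
Enabling feature: C4 carries a methyl group and an oxygen and lies 1,3 to the quaternary C10 across C5, so C3=C4(CH3) can be an isopropenyl group on C5 and C1≡C2 an ethynyl group on C10; 6-endo attack of C3 on C2 then leaves the cation on tertiary C4, where the 4-OH must enter (the same water capture that ends eudesmane biosynthesis), and the new C1=C2 bond makes C3 the only allylic CH2.
Stereochemistry: C5 comes from verbenone, C10 from cuprate attack anti to the gem-dimethyl bridge, C4 from anti addition of water on the α face in the key step, C3 from suprafacial SeO2 oxygen transfer on the α face, and the side-chain centre from (S)-1-bromo-2-methylbutane.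

Key step: step 7

Remark: eudesmane numbering (ring A = C1–C5 and C10, ring B = C5–C10, C14 on C10, C15 on C4, C11–C13 = isopropylidene) is used for all intermediates; (1R,5R)-(+)-verbenone, the enantiomer related to (1R)-(+)-α-pinene, is taken as commercially available.

**Route**

Step 1
Reactants: 1 (1R,5R)-(+)-verbenone
Product: 2 (1R,4S,5S)-4-ethenyl-4,6,6-trimethylbicyclo[3.1.1]heptan-2-one (vinyl anti to the CMe2 bridge)
Conditions: CH2=CHMgBr, CuBr·SMe2 (20 mol %), THF, −40 to 0 °C; 1 M HCl
Reagents that add atoms: vinylmagnesium bromide, C=C[Mg]Br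
Why: Copper-catalysed conjugate addition of the Grignard reagent to the β-methyl enone should create the quaternary carbon C10, the vinyl group entering the enone face on the CH2-bridge side, anti to the shielding gem-dimethyl bridge.

Step 2
Reactants: 2 (1R,4S,5S)-4-ethenyl-4,6,6-trimethylbicyclo[3.1.1]heptan-2-one
Product: 4 (1R,4R,5S)-4-formyl-4,6,6-trimethylbicyclo[3.1.1]heptan-2-one, via ozonide 3 (not isolated)
Conditions: O3, CH2Cl2, −78 °C; Me2S, −78 °C to rt
Reagents that add atoms: ozone, [O-][O+]=O
Why: Ozonolysis with reductive work-up cleaves the only C=C bond and leaves C1 as a formyl group on C10 without touching a stereocentre.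

Step 3
Reactants: 4 (1R,4R,5S)-4-formyl-4,6,6-trimethylbicyclo[3.1.1]heptan-2-one
Product: 5 (1R,4R,5S)-4-ethynyl-4,6,6-trimethylbicyclo[3.1.1]heptan-2-one
Conditions: dimethyl (1-diazo-2-oxopropyl)phosphonate, K2CO3, MeOH, 0 °C to rt
Reagents that add atoms: dimethyl (1-diazo-2-oxopropyl)phosphonate, COP(=O)(OC)C(=[N+]=[N-])C(C)=O
Why: Seyferth–Gilbert homologation with the Ohira–Bestmann reagent should convert the non-enolisable aldehyde into the terminal alkyne (adding C2), the hindered ketone being inert to the phosphonate anion.

Step 4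
Reactants: 5 (1R,4R,5S)-4-ethynyl-4,6,6-trimethylbicyclo[3.1.1]heptan-2-one
Product: 8 (3R,4S)-3-ethynyl-3-methyl-4-(prop-1-en-2-yl)cyclohexan-1-one, via tertiary iodide 6 (not isolated), via isopropenyl enol silane 7 (not isolated)
Conditions: Me3SiI, CH2Cl2, −20 to 0 °C; DBU, 0 °C to rt; 1 M HCl
Reagents that add atoms: none
Why: O-silylation lets iodide open the strained cyclobutane at the tertiary bridge carbon (homoconjugate ring opening of a cyclobutyl ketone, as used for nopinones), the C7–C4 bond being the one aligned with the carbonyl π system, and E2 loss of HI toward a methyl group then gives the isopropenyl group on C5 while C5 and C10 stay untouched.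

Step 5
Reactants: 8 (3R,4S)-3-ethynyl-3-methyl-4-(prop-1-en-2-yl)cyclohexan-1-one
Product: 10 (4S,5R)-5-ethynyl-2-(2-hydroxypropan-2-yl)-5-methyl-4-(prop-1-en-2-yl)cyclohexan-1-one (both C7 epimers), via lithium enolate 9 (not isolated)
Conditions: LiN(SiMe3)2 (1.05 equiv), THF, −78 °C; acetone, −78 °C; aq NH4Cl
Reagents that add atoms: acetone, CC(C)=O
Why: Kinetic deprotonation should take a C7 proton, away from quaternary C10 and in preference to the less acidic alkyne C–H, and the lithium enolate adds to acetone in a crossed aldol addition whose new C7 centre is removed again in step 6.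

Step 6
Reactants: 10 (4S,5R)-5-ethynyl-2-(2-hydroxypropan-2-yl)-5-methyl-4-(prop-1-en-2-yl)cyclohexan-1-one
Product: 12 (4S,5R)-5-ethynyl-5-methyl-4-(prop-1-en-2-yl)-2-(propan-2-ylidene)cyclohexan-1-one, via mesylate 11 (not isolated)
Conditions: MeSO2Cl, Et3N, CH2Cl2, 0 °C; DBU, rt
Reagents that add atoms: none
Why: Mesylation of the tertiary aldol hydroxyl and E1cB elimination through the C7 enolate complete the aldol condensation to the conjugated isopropylidene ketone, and DBU should equilibrate any β,γ-isomer into conjugation.

Step 7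
Reactants: 12 (4S,5R)-5-ethynyl-5-methyl-4-(prop-1-en-2-yl)-2-(propan-2-ylidene)cyclohexan-1-one
Product: 13 4α-hydroxy-5α,10β-eudesma-1,7(11)-dien-8-one
Conditions: [(2-biphenylyl)(t-Bu)2PAu(NCMe)]SbF6 (2 mol %), 1,4-dioxane/H2O 10:1, rt
Reagents that add atoms: water, O
Why: Cationic monovalent gold binds the terminal alkyne C1≡C2, the CH2 carbon of the isopropenyl group (C3) attacks the terminal alkyne carbon C2 so that the positive charge develops on tertiary C4 and gold sits on C1, water adds to C4, and protodeauration of the C1–Au bond leaves the C1=C2 double bond. The closest known reaction type is the gold-catalysed hydroxy- or alkoxycyclisation of 1,5-enynes that carry a 1,1-disubstituted alkene, a nucleophile-terminated cation–olefin cyclisation that here ends like the water capture of the eudesmyl C4 cation in biosynthesis. Ring A closes in the 6-endo-dig mode through a chair-like transition state built on the ring B chair that holds ethynyl and isopropenyl trans-diequatorial. The only new stereocentre, C4, is controlled by C5 and C10: one alkene face is turned to the alkyne and water enters anti to the new C2–C3 bond from the α face, which is also the face not screened by the axial C10 methyl, so the hydroxyl should become equatorial (4α) and the methyl axial (4β). The step needs endo over exo regioselectivity and water capture over proton loss or alkyne hydration; the first should follow from the normal endo mode of 1,5-enynes with the charge on tertiary C4 and from the crowding of C1 next to quaternary C10, the second from a bulky biaryl phosphine ligand, excess water and room temperature, and participation of the C8 carbonyl is excluded because its attack on C1 would need a bridgehead oxocarbenium ion.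

Step 8
Reactants: 13 4α-hydroxy-5α,10β-eudesma-1,7(11)-dien-8-one
Product: 14 3α,4α-dihydroxy-5α,10β-eudesma-1,7(11)-dien-8-one
Conditions: SeO2 (20 mol %), t-BuOOH, CH2Cl2, 0 °C to rt
Reagents that add atoms: selenium dioxide, O=[Se]=O (oxygen carrier); tert-butyl hydroperoxide, CC(C)(C)OO (terminal oxidant)
Why: Allylic hydroxylation with SeO2 (ene reaction, then [2,3]-sigmatropic shift) can only use the C3 hydrogens because C10 is quaternary, and selenium should add to C1 on the α face anti to the C10 methyl with removal of the axial 3α hydrogen, so that oxygen returns to C3 on the same α face, cis to the 4α-OH, while the electron-poor tetrasubstituted enone alkene reacts far more slowly in the ene step.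

Step 9
Reactants: 14 3α,4α-dihydroxy-5α,10β-eudesma-1,7(11)-dien-8-one
Product: 15 3α,4α-dihydroxy-5α,10β-eudesm-7(11)-en-8-one
Conditions: H2 (3 atm), RhCl(PPh3)3 (5 mol %), benzene/EtOH, rt
Reagents that add atoms: none
Why: Homogeneous hydrogenation with RhCl(PPh3)3 should saturate the cis-disubstituted C1=C2 bond and leave the tetrasubstituted conjugated C7=C11 bond and the ketone untouched, and no stereocentre is formed.

Step 10
Reactants: 16 (S)-1-bromo-2-methylbutane
Product: 18 (S)-3-methylpentanoic acid, via Grignard reagent 17 (not isolated)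
Conditions: Mg, THF, reflux; CO2 (solid), −78 °C to rt; 1 M HCl
Reagents that add atoms: carbon dioxide, O=C=O
Why: Carboxylation of the Grignard reagent adds the carboxyl carbon without touching the stereocentre, which is β to magnesium and configurationally stable.

Step 11
Reactants: 15 3α,4α-dihydroxy-5α,10β-eudesm-7(11)-en-8-one; 18 (S)-3-methylpentanoic acid
Product: 20 3α-[(S)-3-methylpentanoyloxy]-4α-hydroxy-5α,10β-eudesm-7(11)-en-8-one, via mixed anhydride 19 (not isolated)
Conditions: 18, 2,4,6-Cl3C6H2COCl, Et3N, THF, rt; then 15, DMAP, toluene, rt to 40 °C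
Reagents that add atoms: none
Why: Yamaguchi esterification should acylate the secondary 3α-hydroxyl only, since the hindered tertiary 4α-hydroxyl does not attack the acylpyridinium ion.

**Compound list**

1 | (1R,5R)-(+)-verbenone, (1R,5R)-4,6,6-trimethylbicyclo[3.1.1]hept-3-en-2-one | CC1=CC(=O)[C@@H]2C[C@H]1C2(C)C | starting material
2 | (1R,4S,5S)-4-ethenyl-4,6,6-trimethylbicyclo[3.1.1]heptan-2-one | C=C[C@]1(C)CC(=O)[C@@H]2C[C@H]1C2(C)C | intermediate
3 | secondary ozonide of 2 (1,2,4-trioxolan-3-yl in place of vinyl, mixture at the acetal carbon) | O1OC(OC1)[C@]2(C)CC(=O)[C@@H]3C[C@H]2C3(C)C | intermediate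
4 | (1R,4R,5S)-4-formyl-4,6,6-trimethylbicyclo[3.1.1]heptan-2-one | O=C[C@]1(C)CC(=O)[C@@H]2C[C@H]1C2(C)C | intermediate
5 | (1R,4R,5S)-4-ethynyl-4,6,6-trimethylbicyclo[3.1.1]heptan-2-one | C#C[C@]1(C)CC(=O)[C@@H]2C[C@H]1C2(C)C | intermediate
6 | [5-ethynyl-4-(2-iodopropan-2-yl)-5-methylcyclohex-1-en-1-yl]oxytrimethylsilane (C5, C10 as in 8) | C#C[C@]1(C)CC(O[Si](C)(C)C)=CC[C@H]1C(C)(C)I | intermediate
7 | [5-ethynyl-5-methyl-4-(prop-1-en-2-yl)cyclohex-1-en-1-yl]oxytrimethylsilane (C5, C10 as in 8) | C#C[C@]1(C)CC(O[Si](C)(C)C)=CC[C@H]1C(C)=C | intermediate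
8 | (3R,4S)-3-ethynyl-3-methyl-4-(prop-1-en-2-yl)cyclohexan-1-one | C#C[C@]1(C)CC(=O)CC[C@H]1C(C)=C | intermediate
9 | lithium enolate of 8 (C7=C8–OLi) | C#C[C@]1(C)CC(O[Li])=CC[C@H]1C(C)=C | intermediate
10 | (4S,5R)-5-ethynyl-2-(2-hydroxypropan-2-yl)-5-methyl-4-(prop-1-en-2-yl)cyclohexan-1-one (C7 epimers) | C#C[C@]1(C)CC(=O)C(C(C)(C)O)C[C@H]1C(C)=C | intermediate
11 | methanesulfonate of 10 | C#C[C@]1(C)CC(=O)C(C(C)(C)OS(C)(=O)=O)C[C@H]1C(C)=C | intermediate
12 | (4S,5R)-5-ethynyl-5-methyl-4-(prop-1-en-2-yl)-2-(propan-2-ylidene)cyclohexan-1-one | C#C[C@]1(C)CC(=O)C(=C(C)C)C[C@H]1C(C)=C | intermediate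
13 | 4α-hydroxy-5α,10β-eudesma-1,7(11)-dien-8-one | C1C=C[C@]2(C)CC(=O)C(=C(C)C)C[C@H]2[C@]1(C)O | intermediate
14 | 3α,4α-dihydroxy-5α,10β-eudesma-1,7(11)-dien-8-one | O[C@@H]1C=C[C@]2(C)CC(=O)C(=C(C)C)C[C@H]2[C@]1(C)O | intermediate
15 | 3α,4α-dihydroxy-5α,10β-eudesm-7(11)-en-8-one | O[C@@H]1CC[C@]2(C)CC(=O)C(=C(C)C)C[C@H]2[C@]1(C)O | intermediate
16 | (S)-1-bromo-2-methylbutane | CC[C@H](C)CBr | starting material
17 | (S)-2-methylbutylmagnesium bromide | CC[C@H](C)C[Mg]Br | intermediate
18 | (S)-3-methylpentanoic acid | CC[C@H](C)CC(=O)O | intermediate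
19 | (S)-3-methylpentanoic 2,4,6-trichlorobenzoic anhydride | CC[C@H](C)CC(=O)OC(=O)c1c(Cl)cc(Cl)cc1Cl | intermediate
20 | 3α-[(S)-3-methylpentanoyloxy]-4α-hydroxy-5α,10β-eudesm-7(11)-en-8-one (CNP0334363.1) | CC[C@H](C)CC(=O)O[C@@H]1CC[C@]2(C)CC(=O)C(=C(C)C)C[C@H]2[C@]1(C)O | target

**Totals**

Total step count: 11. Longest linear sequence: 10 steps (steps 1–9 and 11).

**Steps most likely to fail**

Step 7. What may go wrong is loss of the C4 cation by proton loss or a 1,2-shift before water can add, or hydration of the alkyne. The fallback gives up water capture and sets out from 12. Water-free cycloisomerisation (PtCl2, toluene, 80 °C) should end by loss of a C3 proton and give the conjugated diene 5α,10β-eudesma-1,3,7(11)-trien-8-one F1. OsO4 (cat.) with N-methylmorpholine N-oxide in acetone/water should then dihydroxylate the trisubstituted, more electron-rich C3=C4 bond from the α face, opposite the axial C10 methyl. This returns to the route at 14 and bypasses step 8.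

Step 8. What may go wrong is incomplete facial control of the oxygen transfer to C3, over-oxidation to the enone, or competing ene attack at the isopropylidene methyls. The fallback sets C3 by hydride delivery and sets out from 13. CrO3·3,5-dimethylpyrazole (CH2Cl2, −20 °C) should take the allylic CH2 to the enone 4α-hydroxy-5α,10β-eudesma-1,7(11)-diene-3,8-dione F2. Conjugate reduction of the unhindered C1=C2–C3=O unit with [(Ph3P)CuH]6 gives 4α-hydroxy-5α,10β-eudesm-7(11)-ene-3,8-dione F3. LiBH(s-Bu)3 (THF, −78 °C) should then attack the C3 ketone from the equatorial direction to give the axial 3α-alcohol, the hindered conjugated C8 ketone being less electrophilic. This returns to the route at 15.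

Step 4. What may go wrong is addition of HI to the alkyne or elimination toward C5 instead of a methyl group. The fallback replaces iodide capture and E2 by acetate capture and thermal syn-elimination, and sets out from 5. BF3·OEt2 and Zn(OAc)2 in Ac2O should open the cyclobutane with acetate capture of the tertiary cation and O-acetylation of the enolate, giving 4-(2-acetoxypropan-2-yl)-5-ethynyl-5-methylcyclohex-1-en-1-yl acetate F4. K2CO3 in MeOH at 0 °C should cleave only the enol acetate to 2-(2-ethynyl-2-methyl-4-oxocyclohexyl)propan-2-yl acetate F5. Gas-phase ester pyrolysis (about 450 °C) should expel acetic acid toward a methyl group. This returns to the route at 8.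

**Further compounds**

F1 | step 7 | 5α,10β-eudesma-1,3,7(11)-trien-8-one | CC1=CC=C[C@]2(C)CC(=O)C(=C(C)C)C[C@@H]12
F2 | step 8 | 4α-hydroxy-5α,10β-eudesma-1,7(11)-diene-3,8-dione | O=C1C=C[C@]2(C)CC(=O)C(=C(C)C)C[C@H]2[C@]1(C)O
F3 | step 8 | 4α-hydroxy-5α,10β-eudesm-7(11)-ene-3,8-dione | O=C1CC[C@]2(C)CC(=O)C(=C(C)C)C[C@H]2[C@]1(C)O
F4 | step 4 | 4-(2-acetoxypropan-2-yl)-5-ethynyl-5-methylcyclohex-1-en-1-yl acetate (C5, C10 as in 8) | C#C[C@]1(C)CC(OC(C)=O)=CC[C@H]1C(C)(C)OC(C)=O
F5 | step 4 | 2-(2-ethynyl-2-methyl-4-oxocyclohexyl)propan-2-yl acetate (C5, C10 as in 8) | C#C[C@]1(C)CC(=O)CC[C@H]1C(C)(C)OC(C)=O
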